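**Plan**
- The target is achiral. Retrosynthesis first removes the acetyl group of ring A, which leaves a symmetric 2,6-dihydroxy-4-methoxyphenyl ring whose two free positions are equivalent.
- Ring B (acetophenone numbering: C1 acetyl, C2 OMe, C3 CH2–ring A, C4 OH, C5 CH3, C6 OH) is fully substituted, with oxygen on the alternate carbons C2, C4 and C6 and with acetyl and methoxy on the adjacent carbons C1 and C2. C1–C2 can therefore come from the two alkyne carbons of a β-methoxy ynone, and C3–C6 from a doubly enolized β-keto ester.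
- Ring B is cut at C1–C6 and C2–C3 into a 1-benzyloxy-1,3-bis(trimethylsilyloxy)diene and 4-methoxybut-3-yn-2-one. The parent β-keto ester is cut by a crossed Claisen disconnection into benzyl propanoate and a 3-arylpropanoic acid derived from 2,4,6-trihydroxybenzaldehyde.
- Forward: ring A aldehyde, then arylpropanoic acid, β-keto ester and diene; the ynone is made in one step; cycloaddition–aromatization closes ring B; hydrogenolysis and a single C-acetylation finish the synthesis.
- No stereocentre is present in the target; the stereocentres of the racemic keto ester and of the cycloadduct are transient.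

Key step: step 8

**Route**

Step 1
Reactants: 1 2,4,6-trihydroxybenzaldehyde
Product: 2 2,6-dihydroxy-4-methoxybenzaldehyde
Conditions: Me2SO4 (1.05 equiv), K2CO3 (1.0 equiv), acetone, 0 → 20 °C
Reagents that add atoms: dimethyl sulfate, COS(=O)(=O)OC
Why: Williamson O-methylation with one equivalent of weak base should occur at the 4-hydroxyl, the most acidic one and not chelated to the formyl group (the selectivity known for 2,4,6-trihydroxyacetophenone), and any di-O-methyl by-product is removed by chromatography.

Step 2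
Reactants: 2 2,6-dihydroxy-4-methoxybenzaldehyde
Product: 3 2,6-bis(benzyloxy)-4-methoxybenzaldehyde
Conditions: BnBr (2.5 equiv), K2CO3 (3 equiv), DMF, 60 °C
Reagents that add atoms: benzyl bromide, BrCc1ccccc1
Why: Williamson benzylation of the two chelated ortho-hydroxyls with excess benzyl bromide in warm DMF is the standard protection of 2-hydroxybenzaldehydes.

Step 3
Reactants: 3 2,6-bis(benzyloxy)-4-methoxybenzaldehyde; 4 2,2-dimethyl-1,3-dioxane-4,6-dione (Meldrum's acid)
Product: 7 3-[2,6-bis(benzyloxy)-4-methoxyphenyl]propanoic acid, via arylidene Meldrum's acid 5 (not isolated), via benzyl Meldrum's acid 6 (not isolated)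
Conditions: 4 (1.1 equiv), HCO2H/Et3N (5:2), 95–100 °C; then H2O, aq. HCl to pH 2
Reagents that add atoms: none
Why: Tandem Knoevenagel condensation, conjugate transfer hydrogenation by formate and decarboxylative opening of the Meldrum's acid ring turns an aromatic aldehyde into the 3-arylpropanoic acid in one flask, and benzyl ethers are inert to formate in the absence of a metal catalyst.

Step 4
Reactants: 7 3-[2,6-bis(benzyloxy)-4-methoxyphenyl]propanoic acid; 8 benzyl propanoate
Product: 10 benzyl 5-[2,6-bis(benzyloxy)-4-methoxyphenyl]-2-methyl-3-oxopentanoate (racemic), via acyl imidazole 9 (not isolated)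
Conditions: 1,1'-carbonyldiimidazole (1.1 equiv), THF, 20 °C; added to the lithium enolate of 8 [8 (3.2 equiv), LiN(i-Pr)2 (3.2 equiv), THF, −78 °C], −78 → −30 °C; aq. HCl (1 M) to pH 5
Reagents that add atoms: none
Why: Crossed Claisen condensation in which the acyl imidazole acylates the preformed lithium ester enolate at low temperature (excess enolate absorbs the liberated imidazole and deprotonates the product) gives the 2-methyl β-keto ester without self-condensation.

Step 5
Reactants: 10 benzyl 5-[2,6-bis(benzyloxy)-4-methoxyphenyl]-2-methyl-3-oxopentanoate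
Product: 11 benzyl 5-[2,6-bis(benzyloxy)-4-methoxyphenyl]-2-methyl-3-(trimethylsilyloxy)pent-2-enoate (E/Z mixture)
Conditions: Et3N (1.6 equiv), Me3SiCl (1.5 equiv), toluene, 20 °C, 72 h; filter, concentrate
Reagents that add atoms: chlorotrimethylsilane, C[Si](C)(C)Cl
Why: Soft enolization and O-silylation of a β-keto ester with Et3N/Me3SiCl gives the ester-conjugated silyl enol ether, the standard first stage of bis(silyloxy)diene synthesis, which also works for 2-alkyl β-keto esters.

Step 6
Reactants: 11 benzyl 5-[2,6-bis(benzyloxy)-4-methoxyphenyl]-2-methyl-3-(trimethylsilyloxy)pent-2-enoate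
Product: 12 (1Z,3Z)-1-benzyloxy-5-[2,6-bis(benzyloxy)-4-methoxyphenyl]-2-methyl-1,3-bis(trimethylsilyloxy)penta-1,3-diene (ketene acetal geometry not controlled and immaterial)
Conditions: LiN(i-Pr)2 (1.5 equiv), THF, −78 °C; Me3SiCl (1.6 equiv), −78 → 20 °C; concentrate, hexane, filter under argon; used crude
Reagents that add atoms: chlorotrimethylsilane, C[Si](C)(C)Cl
Why: Vinylogous (γ) deprotonation of the silyloxy enoate and O-silylation of the dienolate at the ester oxygen is the standard second stage of 1-alkoxy-1,3-bis(silyloxy)diene synthesis, and the moisture-sensitive diene is carried on at once.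

Step 7
Reactants: 13 2-chloro-1,1-dimethoxyethane (chloroacetaldehyde dimethyl acetal); 14 N-methoxy-N-methylacetamide
Product: 16 4-methoxybut-3-yn-2-one, via lithium methoxyacetylide 15 (not isolated)
Conditions: Et2NH (3.3 equiv), n-BuLi (3.2 equiv), THF, 0 °C; 13 (1.05 equiv), 0 °C, 2 h; 14 (1.0 equiv), −78 → −20 °C; inverse quench into cold aq. citric acid/Et2O; concentrate cold
Reagents that add atoms: none
Why: Double elimination and metalation of the chloroacetal by LiNEt2 gives the alkoxyacetylide in the flask, and its acylation by the N-methoxy-N-methylamide stops at the chelated tetrahedral adduct, so the ynone is released only in the cold acidic quench, which keeps the amines protonated and away from the push–pull alkyne.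

Step 8
Reactants: 12 (1Z,3Z)-1-benzyloxy-5-[2,6-bis(benzyloxy)-4-methoxyphenyl]-2-methyl-1,3-bis(trimethylsilyloxy)penta-1,3-diene; 16 4-methoxybut-3-yn-2-one
Product: 19 1-[2-benzyloxy-5-{[2,6-bis(benzyloxy)-4-methoxyphenyl]methyl}-4-hydroxy-6-methoxy-3-methylphenyl]ethanone, via cycloadduct 17 (not isolated), via aryl silyl ether 18 (not isolated)
Conditions: 12 (1.5 equiv), 16 (1.0 equiv), toluene, −20 → 20 °C, then 60 °C; then THF, 1 M aq. HCl, 0 °C
Reagents that add atoms: none
Why: Proposed new method: diene 12 is the doubly enolized form of a β-keto ester and should attack through its most nucleophilic terminus C4 (the former γ-carbon, which carries the ring A benzyl group) the methoxy-bearing β-carbon of the push–pull ynone 16, while the ketene acetal carbon C1 bonds to the acetyl-bearing α-carbon, either in one asynchronous suprafacial (4+2) cycloaddition or by Mukaiyama–Michael addition followed by 6-(enolexo)-exo-trig closure of the allenyl silyl ether onto the silyloxycarbenium carbon; both paths give cyclohexa-1,4-diene 17. The closest known reaction type is the cycloaddition–aromatization of 1-alkoxy-1,3-bis(silyloxy)buta-1,3-dienes with acetylenic esters and ketones to resorcinol derivatives, whereas a β-alkoxy ynone (less electrophilic through donation from oxygen) and a diene substituted at both C2 and C4 have not been combined in this way. Ring B is thus closed as a six-membered carbocycle, and 1,4-elimination of Me3SiOH from the ketal carbon and C4–H of 17 aromatizes it to silyl ether 18, which the dilute acid cleaves to phenol 19. The two sp3 centres of 17 are lost on aromatization, so no stereocentre has to be controlled. The one selectivity needed is the mutual orientation of the partners, and polarity matching secures it: the β-carbon of 16 is the electrophilic site and, since it stays sp2 after attack, methoxide cannot be expelled and the single O-methyl group of ring B is retained. The methyl ynol ether cannot undergo the retro-ene loss of an alkene that ethyl analogues suffer on heating, and the slim alkyne suits the hindered diene termini.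

Step 9
Reactants: 19 1-[2-benzyloxy-5-{[2,6-bis(benzyloxy)-4-methoxyphenyl]methyl}-4-hydroxy-6-methoxy-3-methylphenyl]ethanone
Product: 20 1-{3-[(2,6-dihydroxy-4-methoxyphenyl)methyl]-4,6-dihydroxy-2-methoxy-5-methylphenyl}ethanone
Conditions: H2 (1 atm), 10% Pd/C, EtOAc/MeOH, 20 °C
Reagents that add atoms: none
Why: Catalytic hydrogenolysis cleaves the three aryl benzyl ethers under neutral conditions, while the diarylmethane C–C bond, the methyl ethers and the hindered di-ortho-substituted aryl ketone should not be reduced at this pressure and temperature.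

Step 10
Reactants: 20 1-{3-[(2,6-dihydroxy-4-methoxyphenyl)methyl]-4,6-dihydroxy-2-methoxy-5-methylphenyl}ethanone
Product: 21 1-{3-[(3-acetyl-2,6-dihydroxy-4-methoxyphenyl)methyl]-4,6-dihydroxy-2-methoxy-5-methylphenyl}ethanone (CNP0360110.0)
Conditions: Ac2O (1.1 equiv), BF3·OEt2 (3 equiv), EtOAc, 0 → 20 °C; then MeOH, aq. NaOAc, 40 °C
Reagents that add atoms: acetic anhydride, CC(=O)OC(C)=O
Why: BF3-mediated Friedel–Crafts C-acetylation can occur only on ring A, since ring B has no free position, at either of its two symmetry-equivalent free carbons, and the first acetyl group (held as its difluoroboron chelate until work-up) deactivates the ring against a second acylation.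

**Compound list**
1 | 2,4,6-trihydroxybenzaldehyde | O=Cc1c(O)cc(O)cc1O | starting material
2 | 2,6-dihydroxy-4-methoxybenzaldehyde | COc1cc(O)c(C=O)c(O)c1 | intermediate
3 | 2,6-bis(benzyloxy)-4-methoxybenzaldehyde | COc1cc(OCc2ccccc2)c(C=O)c(OCc2ccccc2)c1 | intermediate
4 | 2,2-dimethyl-1,3-dioxane-4,6-dione (Meldrum's acid) | CC1(C)OC(=O)CC(=O)O1 | starting material
5 | 5-{[2,6-bis(benzyloxy)-4-methoxyphenyl]methylidene}-2,2-dimethyl-1,3-dioxane-4,6-dione | COc1cc(OCc2ccccc2)c(C=C2C(=O)OC(C)(C)OC2=O)c(OCc2ccccc2)c1 | intermediate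
6 | 5-{[2,6-bis(benzyloxy)-4-methoxyphenyl]methyl}-2,2-dimethyl-1,3-dioxane-4,6-dione | COc1cc(OCc2ccccc2)c(CC2C(=O)OC(C)(C)OC2=O)c(OCc2ccccc2)c1 | intermediate
7 | 3-[2,6-bis(benzyloxy)-4-methoxyphenyl]propanoic acid | COc1cc(OCc2ccccc2)c(CCC(=O)O)c(OCc2ccccc2)c1 | intermediate
8 | benzyl propanoate | CCC(=O)OCc1ccccc1 | starting material
9 | 3-[2,6-bis(benzyloxy)-4-methoxyphenyl]-1-(imidazol-1-yl)propan-1-one | COc1cc(OCc2ccccc2)c(CCC(=O)n2ccnc2)c(OCc2ccccc2)c1 | intermediate
10 | benzyl 5-[2,6-bis(benzyloxy)-4-methoxyphenyl]-2-methyl-3-oxopentanoate (racemic) | COc1cc(OCc2ccccc2)c(CCC(=O)C(C)C(=O)OCc2ccccc2)c(OCc2ccccc2)c1 | intermediate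
11 | benzyl 5-[2,6-bis(benzyloxy)-4-methoxyphenyl]-2-methyl-3-(trimethylsilyloxy)pent-2-enoate (E/Z mixture) | COc1cc(OCc2ccccc2)c(CCC(O[Si](C)(C)C)=C(C)C(=O)OCc2ccccc2)c(OCc2ccccc2)c1 | intermediate
12 | (1Z,3Z)-1-benzyloxy-5-[2,6-bis(benzyloxy)-4-methoxyphenyl]-2-methyl-1,3-bis(trimethylsilyloxy)penta-1,3-diene | COc1cc(OCc2ccccc2)c(C/C=C(/C(C)=C(/OCc2ccccc2)O[Si](C)(C)C)O[Si](C)(C)C)c(OCc2ccccc2)c1 | intermediate
13 | 2-chloro-1,1-dimethoxyethane | COC(CCl)OC | starting material
14 | N-methoxy-N-methylacetamide | CON(C)C(C)=O | starting material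
15 | lithium methoxyacetylide | [Li]C#COC | intermediate
16 | 4-methoxybut-3-yn-2-one | COC#CC(C)=O | intermediate
17 | 1-[6-benzyloxy-3-{[2,6-bis(benzyloxy)-4-methoxyphenyl]methyl}-2-methoxy-5-methyl-4,6-bis(trimethylsilyloxy)cyclohexa-1,4-dien-1-yl]ethanone (mixture of stereoisomers) | CC(=O)C1=C(OC)C(Cc2c(OCc3ccccc3)cc(OC)cc2OCc2ccccc2)C(O[Si](C)(C)C)=C(C)C1(OCc4ccccc4)O[Si](C)(C)C | intermediate
18 | 1-[2-benzyloxy-5-{[2,6-bis(benzyloxy)-4-methoxyphenyl]methyl}-6-methoxy-3-methyl-4-(trimethylsilyloxy)phenyl]ethanone | CC(=O)c1c(OCc2ccccc2)c(C)c(O[Si](C)(C)C)c(Cc2c(OCc3ccccc3)cc(OC)cc2OCc2ccccc2)c1OC | intermediate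
19 | 1-[2-benzyloxy-5-{[2,6-bis(benzyloxy)-4-methoxyphenyl]methyl}-4-hydroxy-6-methoxy-3-methylphenyl]ethanone | CC(=O)c1c(OCc2ccccc2)c(C)c(O)c(Cc2c(OCc3ccccc3)cc(OC)cc2OCc2ccccc2)c1OC | intermediate
20 | 1-{3-[(2,6-dihydroxy-4-methoxyphenyl)methyl]-4,6-dihydroxy-2-methoxy-5-methylphenyl}ethanone | CC(=O)c1c(O)c(C)c(O)c(Cc2c(O)cc(OC)cc2O)c1OC | intermediate
21 | 1-{3-[(3-acetyl-2,6-dihydroxy-4-methoxyphenyl)methyl]-4,6-dihydroxy-2-methoxy-5-methylphenyl}ethanone | COc1cc(O)c(Cc2c(O)c(C)c(O)c(C(C)=O)c2OC)c(O)c1C(C)=O | target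

**Count and risks**

Total step count: 10. Longest linear sequence: 9 steps (steps 1–6 and 8–10, from 1 to 21); step 7 is a one-step branch.

Steps most likely to fail:

1. Step 8. The push–pull alkyne may be too weakly electrophilic, so that the diene is lost by desilylation or silyl migration before it reacts. Attack may also take place at the ketone carbonyl in place of the β-carbon, or the open-chain Michael adduct may fail to close. The fallback uses known chemistry, sets out from aldehyde 3 and comes back to the route at 20. Reduction of 3 with NaBH4 (THF/MeOH, 0 °C) gives [2,6-bis(benzyloxy)-4-methoxyphenyl]methanol F1. This very electron-rich benzylic alcohol is added slowly to an excess of the known natural acetophenone 1-(2,4-dihydroxy-6-methoxy-3-methylphenyl)ethanone F2 (taken to be purchasable from a natural-product supplier) with catalytic TsOH·H2O in MeCN at 20 °C. The benzylic cation then alkylates the only free ring position of F2 (C5, between the 4-hydroxyl and the 6-methoxy group) in a Friedel–Crafts benzylation, giving 1-[3-{[2,6-bis(benzyloxy)-4-methoxyphenyl]methyl}-4,6-dihydroxy-2-methoxy-5-methylphenyl]ethanone F3. Hydrogenolysis of its two benzyl ethers (H2, Pd/C, EtOAc/MeOH) gives 20, which enters step 10.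

2. Step 10. The Lewis acid may cleave the methylene bridge by ipso-protonation and loss of a benzylic cation, which would scramble the two aryl units. O-acetylation without migration to carbon, or a second C-acylation of ring A, are further possibilities. The fallback sets out from 19 and comes back at 21. Bromination of 19 with NBS (1.0 equiv, MeCN, −20 °C) at one of the two equivalent free positions of ring A, the only activated aromatic C–H positions in the molecule, gives 1-[2-benzyloxy-5-{[2,6-bis(benzyloxy)-3-bromo-4-methoxyphenyl]methyl}-4-hydroxy-6-methoxy-3-methylphenyl]ethanone F4. Stille coupling with tributyl(1-ethoxyvinyl)stannane (Pd(PPh3)4, toluene, 100 °C) gives the enol ether 1-[2-benzyloxy-5-{[2,6-bis(benzyloxy)-3-(1-ethoxyethenyl)-4-methoxyphenyl]methyl}-4-hydroxy-6-methoxy-3-methylphenyl]ethanone F5. Dilute aq. HCl in THF hydrolyses it to the diketone 1-[3-{[3-acetyl-4-benzyloxy-2-hydroxy-6-methoxy-5-methylphenyl]methyl}-2,4-bis(benzyloxy)-6-methoxyphenyl]ethanone F6. Hydrogenolysis (H2, Pd/C) of the three benzyl ethers then gives 21 without any acid-mediated acylation.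

3. Step 3. The Knoevenagel condensation may stall with the hindered, strongly deactivated aldehyde. Alternatively, the benzylic C–C bond of the Meldrum's acid adduct may ionize in the hot acidic medium, with reduction of the stabilized cation by formate. The fallback sets out from 3 and comes back at 7. Horner–Wadsworth–Emmons olefination of 3 with trimethyl phosphonoacetate (NaH, THF, 0 → 20 °C) gives methyl (2E)-3-[2,6-bis(benzyloxy)-4-methoxyphenyl]prop-2-enoate F7. Conjugate reduction with Mg in MeOH, which leaves benzyl ethers intact, gives methyl 3-[2,6-bis(benzyloxy)-4-methoxyphenyl]propanoate F8. Saponification (LiOH, THF/H2O) gives acid 7.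

**Further compounds**
F1 | step 8 | [2,6-bis(benzyloxy)-4-methoxyphenyl]methanol | COc1cc(OCc2ccccc2)c(CO)c(OCc2ccccc2)c1
F2 | step 8 | 1-(2,4-dihydroxy-6-methoxy-3-methylphenyl)ethanone (purchased) | CC(=O)c1c(O)c(C)c(O)cc1OC
F3 | step 8 | 1-[3-{[2,6-bis(benzyloxy)-4-methoxyphenyl]methyl}-4,6-dihydroxy-2-methoxy-5-methylphenyl]ethanone | CC(=O)c1c(O)c(C)c(O)c(Cc2c(OCc3ccccc3)cc(OC)cc2OCc2ccccc2)c1OC
F4 | step 10 | 1-[2-benzyloxy-5-{[2,6-bis(benzyloxy)-3-bromo-4-methoxyphenyl]methyl}-4-hydroxy-6-methoxy-3-methylphenyl]ethanone | CC(=O)c1c(OCc2ccccc2)c(C)c(O)c(Cc2c(OCc3ccccc3)cc(OC)c(Br)c2OCc2ccccc2)c1OC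
F5 | step 10 | 1-[2-benzyloxy-5-{[2,6-bis(benzyloxy)-3-(1-ethoxyethenyl)-4-methoxyphenyl]methyl}-4-hydroxy-6-methoxy-3-methylphenyl]ethanone | CC(=O)c1c(OCc2ccccc2)c(C)c(O)c(Cc2c(OCc3ccccc3)cc(OC)c(C(=C)OCC)c2OCc2ccccc2)c1OC
F6 | step 10 | 1-[3-{[3-acetyl-4-benzyloxy-2-hydroxy-6-methoxy-5-methylphenyl]methyl}-2,4-bis(benzyloxy)-6-methoxyphenyl]ethanone | CC(=O)c1c(OCc2ccccc2)c(C)c(O)c(Cc2c(OCc3ccccc3)cc(OC)c(C(C)=O)c2OCc2ccccc2)c1OC
F7 | step 3 | methyl (2E)-3-[2,6-bis(benzyloxy)-4-methoxyphenyl]prop-2-enoate | COC(=O)/C=C/c1c(OCc2ccccc2)cc(OC)cc1OCc1ccccc1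
F8 | step 3 | methyl 3-[2,6-bis(benzyloxy)-4-methoxyphenyl]propanoate | COC(=O)CCc1c(OCc2ccccc2)cc(OC)cc1OCc1ccccc1
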